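## Retrosynthetic overview

- **Feature:** ring C carries three adjacent oxygenated carbons (C–OAr to ring B, C–OH, C–OH). The CH2CH2 bridge to ring D sits para to the central C–OH, between the two ring C–H carbons. This is the O-pattern of C4/C3/C2 of a 4-aryloxyacetoacetate joined to a 2-substituted malondialdehyde.
- **Endgame:** the outer catechol OH is traced back to a CO2Me group (ester, CH2OH, CHO, Dakin oxidation). The phenols of rings A and D are carried as methyl ethers and freed last with BBr3.
- **Key disconnection:** the ring C bonds C(OAr)–CH and C(CO2Me)–CH are cut. This gives a 4-aryloxy-1,3-bis(silyloxy)diene (three-carbon dinucleophile, rings A and B) and a symmetric 2-substituted 1,1,3,3-tetraethoxypropane (three-carbon dielectrophile, ring D).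
- **The two arms:** Wittig olefination and hydrogenation give the A–B bibenzyl phenol, whose oxygen is attached to the sp3 CH2Cl carbon of methyl 4-chloroacetoacetate, so no aryl–O coupling is needed. The acetal arm runs from 4-(3-methoxyphenyl)butanoic acid through the aldehyde and enol ether to the orthoformate adduct.
- **Ring order:** rings A, B and D are bought intact. Ring C is the only ring built, in the convergent step.

Key step: step 11

Remark on the chemistry: the target has no stereocentre, and every alkene geometry or sp3 stereocentre that appears on the way is erased later. Such intermediates are therefore carried as isomer mixtures and drawn without configuration.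

## Route

Step 1
Reactants: 1 4-(benzyloxy)benzaldehyde; 2 (3-methoxybenzyl)triphenylphosphonium chloride
Product: 3 1-(benzyloxy)-4-[2-(3-methoxyphenyl)ethenyl]benzene (E/Z mixture)
Conditions: KOtBu (1.1 equiv), THF, 0 °C → rt
Reagents that add atoms: none
Why: Wittig olefination of an aromatic aldehyde with a semi-stabilised benzyl ylide is dependable, the E/Z mixture does not matter because the alkene is saturated next, and the benzyl ether avoids an unreactive phenoxide aldehyde.

Step 2
Reactants: 3 1-(benzyloxy)-4-[2-(3-methoxyphenyl)ethenyl]benzene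
Product: 4 4-[2-(3-methoxyphenyl)ethyl]phenol
Conditions: H2 (1 atm), 10% Pd/C, EtOAc–MeOH, rt
Reagents that add atoms: none
Why: Catalytic hydrogenation over Pd/C saturates the stilbene and hydrogenolyses the benzyl aryl ether in one operation, while the aryl methyl ether is inert.

Step 3
Reactants: 4 4-[2-(3-methoxyphenyl)ethyl]phenol; 5 methyl 4-chloroacetoacetate
Product: 6 methyl 4-{4-[2-(3-methoxyphenyl)ethyl]phenoxy}-3-oxobutanoate
Conditions: NaH (2.2 equiv), THF, 0 °C; then 5 dropwise, 0 °C → rt; 1 M HCl
Reagents that add atoms: none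
Why: Williamson ether synthesis at the primary α-chloro ketone carbon, in which the second equivalent of NaH holds 5 as its C2 enolate and so shields the keto ester from condensation while the phenoxide displaces chloride.

Step 4
Reactants: 6 methyl 4-{4-[2-(3-methoxyphenyl)ethyl]phenoxy}-3-oxobutanoate
Product: 7 methyl 4-{4-[2-(3-methoxyphenyl)ethyl]phenoxy}-3-(trimethylsilyloxy)but-2-enoate (isomer mixture)
Conditions: Me3SiCl (1.5 equiv), NEt3 (1.5 equiv), toluene, rt, 48 h; filtration under Ar
Reagents that add atoms: chlorotrimethylsilane, C[Si](C)(C)Cl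
Why: Soft enolisation and O-silylation of the β-keto ester gives the ester-conjugated silyl enol ether, the standard first stage in making a 1,3-bis(silyloxy)diene.

Step 5
Reactants: 7 methyl 4-{4-[2-(3-methoxyphenyl)ethyl]phenoxy}-3-(trimethylsilyloxy)but-2-enoate
Product: 8 1-methoxy-4-{4-[2-(3-methoxyphenyl)ethyl]phenoxy}-1,3-bis(trimethylsilyloxy)buta-1,3-diene (isomer mixture)
Conditions: LiN(iPr)2 (1.5 equiv), THF, −78 °C; Me3SiCl (1.5 equiv), −78 °C → rt; hexane, filtration under Ar, used crude
Reagents that add atoms: chlorotrimethylsilane, C[Si](C)(C)Cl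
Why: Kinetic γ-deprotonation of the β-silyloxy crotonate at C4, which the aryloxy group acidifies further, followed by O-silylation at the ester oxygen gives the bis(silyl) dienol ether, and the non-aqueous work-up preserves it.

Step 6
Reactants: 9 4-(3-methoxyphenyl)butanoic acid
Product: 10 4-(3-methoxyphenyl)butan-1-ol
Conditions: LiAlH4, THF, 0 °C → rt; aqueous work-up
Reagents that add atoms: none
Why: Hydride reduction of a carboxylic acid to the primary alcohol, with the anisole ring inert.

Step 7
Reactants: 10 4-(3-methoxyphenyl)butan-1-ol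
Product: 11 4-(3-methoxyphenyl)butanal
Conditions: TEMPO (10 mol%), PhI(OAc)2 (1.1 equiv), CH2Cl2, rt
Reagents that add atoms: none
Why: The oxoammonium-catalysed (TEMPO) oxidation of a primary alcohol stops at the aldehyde in the absence of water and leaves the arene untouched.

Step 8
Reactants: 11 4-(3-methoxyphenyl)butanal; 12 triethyl orthoformate
Product: 13 1-(4,4-diethoxybutyl)-3-methoxybenzene
Conditions: 12 (2 equiv, neat), p-TsOH·H2O (1 mol%), rt; NEt3 quench
Reagents that add atoms: triethyl orthoformate (12), CCOC(OCC)OCC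
Why: Acid-catalysed acetalisation with the orthoformate as ethoxy donor and water scavenger, under trace acid at room temperature that is too mild to cause cyclisation onto the arene.

Step 9
Reactants: 13 1-(4,4-diethoxybutyl)-3-methoxybenzene
Product: 14 1-(4-ethoxybut-3-en-1-yl)-3-methoxybenzene (E/Z mixture)
Conditions: Me3SiOTf (1.2 equiv), iPr2NEt (1.4 equiv), CH2Cl2, −20 °C → rt; aq. NaHCO3
Reagents that add atoms: none
Why: Silyl triflate activates one acetal oxygen and the hindered amine removes the α-proton at once (1,2-elimination of ethanol as its silyl ether), so the enol ether forms in a buffered, non-acidic medium.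

Step 10
Reactants: 14 1-(4-ethoxybut-3-en-1-yl)-3-methoxybenzene; 12 triethyl orthoformate
Product: 15 1,1,3,3-tetraethoxy-2-[2-(3-methoxyphenyl)ethyl]propane
Conditions: 12 (3 equiv, neat), BF3·OEt2 (5 mol%), 0 °C → rt; solid Na2CO3 quench; chromatography on NEt3-deactivated silica
Reagents that add atoms: triethyl orthoformate (12), CCOC(OCC)OCC
Why: Lewis-acid-catalysed addition of an orthoester to an enol ether, in which BF3 ionises the orthoformate in preference to any acetal, the stabilised diethoxycarbenium ion adds to the nucleophilic β-carbon, and ethoxide transfer caps the new oxocarbenium ion as the second acetal.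

Step 11
Reactants: 8 1-methoxy-4-{4-[2-(3-methoxyphenyl)ethyl]phenoxy}-1,3-bis(trimethylsilyloxy)buta-1,3-diene; 15 1,1,3,3-tetraethoxy-2-[2-(3-methoxyphenyl)ethyl]propane
Product: 18 methyl 2-hydroxy-5-[2-(3-methoxyphenyl)ethyl]-3-{4-[2-(3-methoxyphenyl)ethyl]phenoxy}benzoate, via open-chain vinylogous aldol adduct 16 (not isolated), via diethoxycyclohexanone ester 17 (not isolated)
Conditions: 8 (1.3 equiv) and 15 premixed, CH2Cl2, 4 Å MS, −78 °C; TiCl4 (1.1 equiv) added last; −78 → 20 °C, 14 h; 10% aq. HCl
Reagents that add atoms: none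
Why: TiCl4 ionises one acetal of 15 to an oxocarbenium ion, which is attacked by the terminal, aryloxy-bearing carbon C4 of diene 8 (the most nucleophilic site, vinylogous Mukaiyama aldol-type addition) to give 16 as its titanium or silyl enolate. Ionisation of the remaining acetal and attack by C2 of the β-keto ester enolate closes ring C in a 6-(enolendo)-exo-trig mode to 17, and two β-eliminations of ethanol followed by enolisation aromatise it to the hydrogen-bonded salicylate 18. The closest known reaction type is the TiCl4-mediated formal [3+3] cyclocondensation of 1,3-bis(silyloxy)-1,3-dienes with 2-alkyl-1,1,3,3-tetraalkoxypropanes to 5-alkylsalicylates, a class that also accepts 4-aryloxy dienes. No stereocentre survives, so the diastereomer make-up of 16 and 17 and the alkene geometry of 8 are irrelevant. Regiochemistry needs no control, because 15 has two identical acetal termini and either order of C4/C2 bonding leads to the same 3-aryloxy-5-alkyl pattern. The selectivity that is needed is capture of the oxocarbenium ion by the diene ahead of six-membered Friedel–Crafts closure onto the tethered anisyl ring D, and it is secured by the far higher nucleophilicity of the silyl dienol ether, by the slight excess of 8, and by adding TiCl4 last at −78 °C.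

Step 12
Reactants: 18 methyl 2-hydroxy-5-[2-(3-methoxyphenyl)ethyl]-3-{4-[2-(3-methoxyphenyl)ethyl]phenoxy}benzoate
Product: 19 2-(hydroxymethyl)-4-[2-(3-methoxyphenyl)ethyl]-6-{4-[2-(3-methoxyphenyl)ethyl]phenoxy}phenol
Conditions: LiAlH4 (2 equiv), THF, 0 °C → rt; sat. aq. NH4Cl
Reagents that add atoms: none
Why: LiAlH4 reduces the ester (after deprotonating the phenol) to the benzylic alcohol, all ethers are untouched, and the near-neutral work-up avoids o-quinone methide formation.

Step 13
Reactants: 19 2-(hydroxymethyl)-4-[2-(3-methoxyphenyl)ethyl]-6-{4-[2-(3-methoxyphenyl)ethyl]phenoxy}phenol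
Product: 20 2-hydroxy-5-[2-(3-methoxyphenyl)ethyl]-3-{4-[2-(3-methoxyphenyl)ethyl]phenoxy}benzaldehyde
Conditions: activated MnO2 (10 equiv), CH2Cl2, rt
Reagents that add atoms: none
Why: Activated MnO2 oxidises benzylic alcohols selectively, the salicylaldehyde is stabilised by its internal hydrogen bond, and the phenol, substituted at both ortho positions and at the para position, cannot undergo oxidative coupling.

Step 14
Reactants: 20 2-hydroxy-5-[2-(3-methoxyphenyl)ethyl]-3-{4-[2-(3-methoxyphenyl)ethyl]phenoxy}benzaldehyde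
Product: 22 5-[2-(3-methoxyphenyl)ethyl]-3-{4-[2-(3-methoxyphenyl)ethyl]phenoxy}benzene-1,2-diol, via aryl formate 21 (not isolated)
Conditions: 30% aq. H2O2 (1.2 equiv), NaOH (2 equiv), THF–H2O, 0 °C → rt, Ar; 1 M HCl
Reagents that add atoms: hydrogen peroxide, OO
Why: Dakin oxidation, in which hydroperoxide adds to the aldehyde, the electron-rich o-phenoxide aryl group migrates to oxygen to give formate 21, and this is saponified in the same flask, with exclusion of air protecting the catechol.

Step 15
Reactants: 22 5-[2-(3-methoxyphenyl)ethyl]-3-{4-[2-(3-methoxyphenyl)ethyl]phenoxy}benzene-1,2-diol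
Product: 23 perrottetin F, 5-[2-(3-hydroxyphenyl)ethyl]-3-{4-[2-(3-hydroxyphenyl)ethyl]phenoxy}benzene-1,2-diol
Conditions: BBr3 (6 equiv), CH2Cl2, −78 °C → rt; ice–water
Reagents that add atoms: none
Why: BBr3 cleaves aryl methyl ethers by complexation and SN2 attack of bromide on the methyl carbon, whereas the diaryl ether offers no sp3 C–O carbon and survives.

## Compound list

1 | 4-(benzyloxy)benzaldehyde | O=Cc1ccc(OCc2ccccc2)cc1 | starting material
2 | (3-methoxybenzyl)triphenylphosphonium chloride | COc1cccc(C[P+](c2ccccc2)(c2ccccc2)c2ccccc2)c1.[Cl-] | starting material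
3 | 1-(benzyloxy)-4-[2-(3-methoxyphenyl)ethenyl]benzene (E/Z mixture) | COc1cccc(C=Cc2ccc(OCc3ccccc3)cc2)c1 | intermediate
4 | 4-[2-(3-methoxyphenyl)ethyl]phenol | COc1cccc(CCc2ccc(O)cc2)c1 | intermediate
5 | methyl 4-chloroacetoacetate | COC(=O)CC(=O)CCl | starting material
6 | methyl 4-{4-[2-(3-methoxyphenyl)ethyl]phenoxy}-3-oxobutanoate | COC(=O)CC(=O)COc1ccc(CCc2cccc(OC)c2)cc1 | intermediate
7 | methyl 4-{4-[2-(3-methoxyphenyl)ethyl]phenoxy}-3-(trimethylsilyloxy)but-2-enoate (isomer mixture) | COC(=O)C=C(O[Si](C)(C)C)COc1ccc(CCc2cccc(OC)c2)cc1 | intermediate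
8 | 1-methoxy-4-{4-[2-(3-methoxyphenyl)ethyl]phenoxy}-1,3-bis(trimethylsilyloxy)buta-1,3-diene (isomer mixture) | COC(O[Si](C)(C)C)=CC(O[Si](C)(C)C)=COc1ccc(CCc2cccc(OC)c2)cc1 | intermediate
9 | 4-(3-methoxyphenyl)butanoic acid | COc1cccc(CCCC(O)=O)c1 | starting material
10 | 4-(3-methoxyphenyl)butan-1-ol | COc1cccc(CCCCO)c1 | intermediate
11 | 4-(3-methoxyphenyl)butanal | COc1cccc(CCCC=O)c1 | intermediate
12 | triethyl orthoformate | CCOC(OCC)OCC | starting material
13 | 1-(4,4-diethoxybutyl)-3-methoxybenzene | CCOC(CCCc1cccc(OC)c1)OCC | intermediate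
14 | 1-(4-ethoxybut-3-en-1-yl)-3-methoxybenzene (E/Z mixture) | CCOC=CCCc1cccc(OC)c1 | intermediate
15 | 1,1,3,3-tetraethoxy-2-[2-(3-methoxyphenyl)ethyl]propane | CCOC(OCC)C(CCc1cccc(OC)c1)C(OCC)OCC | intermediate
16 | methyl 6-(diethoxymethyl)-5-ethoxy-8-(3-methoxyphenyl)-4-{4-[2-(3-methoxyphenyl)ethyl]phenoxy}-3-oxooctanoate (diastereomer mixture, drawn as the neutral keto form, not isolated) | COC(=O)CC(=O)C(Oc1ccc(CCc2cccc(OC)c2)cc1)C(OCC)C(CCc1cccc(OC)c1)C(OCC)OCC | intermediate
17 | methyl 2,4-diethoxy-3-[2-(3-methoxyphenyl)ethyl]-5-{4-[2-(3-methoxyphenyl)ethyl]phenoxy}-6-oxocyclohexane-1-carboxylate (diastereomer mixture, drawn as the neutral keto form, not isolated) | COC(=O)C1C(OCC)C(CCc2cccc(OC)c2)C(OCC)C(Oc2ccc(CCc3cccc(OC)c3)cc2)C1=O | intermediate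
18 | methyl 2-hydroxy-5-[2-(3-methoxyphenyl)ethyl]-3-{4-[2-(3-methoxyphenyl)ethyl]phenoxy}benzoate | COC(=O)c1cc(CCc2cccc(OC)c2)cc(Oc2ccc(CCc3cccc(OC)c3)cc2)c1O | intermediate
19 | 2-(hydroxymethyl)-4-[2-(3-methoxyphenyl)ethyl]-6-{4-[2-(3-methoxyphenyl)ethyl]phenoxy}phenol | OCc1cc(CCc2cccc(OC)c2)cc(Oc2ccc(CCc3cccc(OC)c3)cc2)c1O | intermediate
20 | 2-hydroxy-5-[2-(3-methoxyphenyl)ethyl]-3-{4-[2-(3-methoxyphenyl)ethyl]phenoxy}benzaldehyde | O=Cc1cc(CCc2cccc(OC)c2)cc(Oc2ccc(CCc3cccc(OC)c3)cc2)c1O | intermediate
21 | 2-hydroxy-5-[2-(3-methoxyphenyl)ethyl]-3-{4-[2-(3-methoxyphenyl)ethyl]phenoxy}phenyl formate (not isolated) | O=COc1cc(CCc2cccc(OC)c2)cc(Oc2ccc(CCc3cccc(OC)c3)cc2)c1O | intermediate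
22 | 5-[2-(3-methoxyphenyl)ethyl]-3-{4-[2-(3-methoxyphenyl)ethyl]phenoxy}benzene-1,2-diol | COc1cccc(CCc2ccc(Oc3cc(CCc4cccc(OC)c4)cc(O)c3O)cc2)c1 | intermediate
23 | perrottetin F | Oc1cccc(CCc2ccc(Oc3cc(CCc4cccc(O)c4)cc(O)c3O)cc2)c1 | target

## Step count and risk

Total step count: 15.
Longest linear sequence: 10 steps (steps 1–5, then 11–15). The arm of steps 6–10 has the same length.

### Steps most likely to fail

**Step 11.**
- What may go wrong: the oxocarbenium ion may be captured intramolecularly by ring D (six-membered Friedel–Crafts closure para to the methoxy group). The diene may be protodesilylated before it reacts. The sequence may also stall before aromatisation.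
- Fallback: the benzannulation is given up and the B–O–C bond is made by a copper-catalysed Ullmann ether synthesis.
- The fallback sets out from phenol 4, which is coupled with commercial 3-bromo-4,5-dimethoxybenzaldehyde (COc1cc(C=O)cc(Br)c1OC; CuI, N,N-dimethylglycine, Cs2CO3, dioxane, 100 °C). This gives 3,4-dimethoxy-5-{4-[2-(3-methoxyphenyl)ethyl]phenoxy}benzaldehyde F1.
- Wittig olefination of F1 with 2 (KOtBu, THF) gives 1,2-dimethoxy-5-[2-(3-methoxyphenyl)ethenyl]-3-{4-[2-(3-methoxyphenyl)ethyl]phenoxy}benzene F2.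
- Hydrogenation (H2, Pd/C) gives 1,2-dimethoxy-5-[2-(3-methoxyphenyl)ethyl]-3-{4-[2-(3-methoxyphenyl)ethyl]phenoxy}benzene F3.
- BBr3 then removes all four methyl groups, and the fallback comes back to the route at target 23.

**Step 10.**
- What may go wrong: the enol ether may add to the ionised product acetal instead of the diethoxycarbenium ion (telomerisation). Prolonged contact with BF3 may also cause Friedel–Crafts ring closure onto ring D.
- Fallback: the second aldehyde carbon is introduced with a stabilised iminium electrophile, and the bis-acetal is bypassed.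
- The fallback sets out from enol ether 14. Vilsmeier–Arnold formylation (POCl3, DMF, 0 °C → rt; aq. K2CO3) gives 3-(dimethylamino)-2-[2-(3-methoxyphenyl)ethyl]prop-2-enal F4.
- Alkaline hydrolysis (NaOH, aq. EtOH, reflux; then acid) gives 2-[2-(3-methoxyphenyl)ethyl]malondialdehyde in its enol form F5.
- Silylation (Me3SiCl, NEt3) gives 2-[2-(3-methoxyphenyl)ethyl]-3-(trimethylsilyloxy)prop-2-enal F6.
- F6 is a 3-silyloxy-2-en-1-one type dielectrophile that is still symmetric in its outcome. It is condensed with diene 8 (TiCl4, CH2Cl2, −78 → 20 °C), and the fallback comes back to the route at salicylate 18.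

**Step 3.**
- What may go wrong: base-induced self-condensation of the chloro keto ester, and slow displacement of chloride on its enolate form.
- Fallback: the β-keto ester is built after the ether bond instead of before it.
- The fallback sets out from phenol 4. Williamson alkylation with chloroacetic acid (NaOH, H2O, reflux; then acid) gives {4-[2-(3-methoxyphenyl)ethyl]phenoxy}acetic acid F7.
- 1,1'-Carbonyldiimidazole in THF converts F7 into 1-(1H-imidazol-1-yl)-2-{4-[2-(3-methoxyphenyl)ethyl]phenoxy}ethan-1-one F8.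
- Masamune–Brooks C-acylation of magnesium methyl malonate (potassium methyl malonate, MgCl2, NEt3, MeCN–THF) with decarboxylation comes back to the route at keto ester 6.

## Further compounds

F1 | step 11 | 3,4-dimethoxy-5-{4-[2-(3-methoxyphenyl)ethyl]phenoxy}benzaldehyde | COc1cc(C=O)cc(Oc2ccc(CCc3cccc(OC)c3)cc2)c1OC
F2 | step 11 | 1,2-dimethoxy-5-[2-(3-methoxyphenyl)ethenyl]-3-{4-[2-(3-methoxyphenyl)ethyl]phenoxy}benzene (E/Z mixture) | COc1cc(C=Cc2cccc(OC)c2)cc(Oc2ccc(CCc3cccc(OC)c3)cc2)c1OC
F3 | step 11 | 1,2-dimethoxy-5-[2-(3-methoxyphenyl)ethyl]-3-{4-[2-(3-methoxyphenyl)ethyl]phenoxy}benzene | COc1cc(CCc2cccc(OC)c2)cc(Oc2ccc(CCc3cccc(OC)c3)cc2)c1OC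
F4 | step 10 | 3-(dimethylamino)-2-[2-(3-methoxyphenyl)ethyl]prop-2-enal | CN(C)C=C(CCc1cccc(OC)c1)C=O
F5 | step 10 | 2-[2-(3-methoxyphenyl)ethyl]malondialdehyde (enol form) | O=CC(CCc1cccc(OC)c1)=CO
F6 | step 10 | 2-[2-(3-methoxyphenyl)ethyl]-3-(trimethylsilyloxy)prop-2-enal | C[Si](C)(C)OC=C(CCc1cccc(OC)c1)C=O
F7 | step 3 | {4-[2-(3-methoxyphenyl)ethyl]phenoxy}acetic acid | OC(=O)COc1ccc(CCc2cccc(OC)c2)cc1
F8 | step 3 | 1-(1H-imidazol-1-yl)-2-{4-[2-(3-methoxyphenyl)ethyl]phenoxy}ethan-1-one | O=C(COc1ccc(CCc2cccc(OC)c2)cc1)n1ccnc1
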